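The strategy removes together the two neighbouring ring A substituents, the C3 hydroxyl and the C4 formyl group (C1 = methyl carbon; C5 carries the diaryl ether oxygen, C6 the depsidone carbonyl). A C3≡C4 aryne, polarised by the C5 oxygen, takes up N,N-dimethylformamide across its C=O bond. C3–O and C4–CHO are thus made in one operation with one regiochemistry. The precursor is the finished depsidone–phthalide tetracycle with C3–OTf and C4–SiMe3, the fumarate as tert-butyl ester, and the ring B phenol and lactol as 4-methoxybenzyl ethers. The triflate is installed only after etherification and lactonisation, because a phenoxide beside the silane would release the aryne too early.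

Key step: step 19

Numbering: ring A as above. Ring B = B1 (depsidone ester O), B2 (CH2O–fumarate), B3 (OH), B4 (phthalide C=O), B5 (bears the lactol carbon), B6 (diaryl ether O). PMB = 4-methoxybenzyl.

Assumption: the lactol carbon equilibrates in solution through the open 2-formylbenzoic acid form, so every acetal intermediate is carried as a racemate, the (R) configuration is fixed last in a crystal lattice, and the product is kept solid and cold; whether quinine or its pseudo-enantiomer quinidine gives the less soluble (R)-salt must be settled by a screen with X-ray analysis of the salt.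

Step 1
Reactants: 1 orcinol (5-methylbenzene-1,3-diol)
Product: 2 1,3-bis(methoxymethoxy)-5-methylbenzene
Conditions: MOMCl, i-Pr2NEt, CH2Cl2, 0 °C → rt
Reagents that add atoms: chloromethyl methyl ether, COCCl
Why: Williamson-type O-alkylation of both phenols installs two acetal ethers that later serve as directing groups for ortho-metalation.

Step 2
Reactants: 2 1,3-bis(methoxymethoxy)-5-methylbenzene
Product: 4 [2,6-bis(methoxymethoxy)-4-methylphenyl]trimethylsilane, via aryllithium 3 (not isolated)
Conditions: n-BuLi, THF, 0 °C; Me3SiCl, −78 °C → rt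
Reagents that add atoms: chlorotrimethylsilane, C[Si](C)(C)Cl
Why: Directed ortho-metalation occurs at the carbon between the two OMOM groups, the most acidic and doubly coordinated site, and the aryllithium is silylated there.

Step 3
Reactants: 4 [2,6-bis(methoxymethoxy)-4-methylphenyl]trimethylsilane
Product: 6 allyl 2,4-bis(methoxymethoxy)-6-methyl-3-(trimethylsilyl)benzoate, via aryllithium 5 (not isolated)
Conditions: s-BuLi, TMEDA, THF, −78 °C; inverse addition to ClCO2CH2CH=CH2, −78 °C → rt
Reagents that add atoms: allyl chloroformate, C=CCOC(=O)Cl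
Why: With the inter-oxygen position blocked by silicon, a second directed ortho-metalation goes to one of the two equivalent positions between OMOM and CH3, and acylation of the hindered aryllithium by the chloroformate stops at the ester.

Step 4
Reactants: 6 allyl 2,4-bis(methoxymethoxy)-6-methyl-3-(trimethylsilyl)benzoate
Product: 8 allyl 2,4-dihydroxy-6-methyl-3-(trimethylsilyl)benzoate, via bis(silyl ether) 7 (not isolated)
Conditions: Me3SiOTf, 2,2'-bipyridyl, MeCN, 0 °C → rt; then H2O, pH 7 buffer
Reagents that add atoms: none
Why: Silyl triflate/bipyridyl cleavage of aromatic MOM ethers runs through aryl silyl ethers in a buffered, practically non-acidic medium, which avoids the protodesilylation that protic acid would cause at this very electron-rich C–SiMe3 bond.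

Step 5
Reactants: 8 allyl 2,4-dihydroxy-6-methyl-3-(trimethylsilyl)benzoate
Product: 9 allyl 4-(allyloxy)-2-hydroxy-6-methyl-3-(trimethylsilyl)benzoate
Conditions: allyl bromide (1.05 equiv), K2CO3, acetone, rt → 40 °C
Reagents that add atoms: allyl bromide, C=CCBr
Why: Williamson etherification selects the hydroxyl para to the ester, because the ortho hydroxyl is hydrogen-bonded to the ester carbonyl and lies between the silane and the ester.

Step 6
Reactants: 10 methyl 5-bromo-2,4-dihydroxybenzoate
Product: 11 methyl 5-bromo-3-formyl-2,4-dihydroxybenzoate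
Conditions: MgCl2, Et3N, (CH2O)n, MeCN, reflux; 1 M HCl work-up
Reagents that add atoms: formaldehyde (as paraformaldehyde), C=O
Why: Casnati–Skattebøl ortho-formylation of the magnesium phenoxide can only reach C3, the sole free position ortho to a hydroxyl, since C5 carries bromine.

Step 7
Reactants: 11 methyl 5-bromo-3-formyl-2,4-dihydroxybenzoate
Product: 12 methyl 5-bromo-2,4-dihydroxy-3-(hydroxymethyl)benzoate
Conditions: NaBH4, THF–H2O, 0 °C; aq. NH4Cl
Reagents that add atoms: none
Why: Borohydride reduction converts the aldehyde to the benzylic alcohol and leaves the methyl ester and aryl bromide untouched, the low temperature suppressing over-reduction through a quinone methide.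

Step 8
Reactants: 12 methyl 5-bromo-2,4-dihydroxy-3-(hydroxymethyl)benzoate
Product: 13 methyl 8-bromo-5-hydroxy-2,2-dimethyl-4H-1,3-benzodioxine-6-carboxylate
Conditions: Me2C(OMe)2, PPTS (cat.), acetone, rt
Reagents that add atoms: 2,2-dimethoxypropane, COC(C)(C)OC
Why: Acid-catalysed transketalisation under equilibrium control closes the six-membered acetonide onto the hydroxyl next to bromine, because only this isomer keeps the strong hydrogen bond between the other hydroxyl and the ester carbonyl.

Step 9
Reactants: 13 methyl 8-bromo-5-hydroxy-2,2-dimethyl-4H-1,3-benzodioxine-6-carboxylate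
Product: 14 methyl 8-bromo-5-(4-methoxybenzyloxy)-2,2-dimethyl-4H-1,3-benzodioxine-6-carboxylate
Conditions: PMBCl, K2CO3, NaI (cat.), MeCN, 60 °C
Reagents that add atoms: 4-methoxybenzyl chloride, COc1ccc(CCl)cc1
Why: Williamson etherification of the only remaining phenol gives an ether that resists base, copper, zerovalent palladium and fluoride and falls later to trifluoroacetic acid.

Step 10
Reactants: 14 methyl 8-bromo-5-(4-methoxybenzyloxy)-2,2-dimethyl-4H-1,3-benzodioxine-6-carboxylate; 15 N,N-dimethylformamide
Product: 17 methyl 8-bromo-7-formyl-5-(4-methoxybenzyloxy)-2,2-dimethyl-4H-1,3-benzodioxine-6-carboxylate, via arylmagnesium chloride 16 (not isolated)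
Conditions: TMPMgCl·LiCl, THF, −25 °C; 15, −25 → 0 °C; aq. NH4Cl
Reagents that add atoms: none
Why: Directed magnesiation with the hindered amide base removes the only aromatic hydrogen, acidified by the flanking bromine and ester, at a temperature that ester, bromide and acetonide tolerate, and Bouveault-type formylation by 15 follows.

Step 11
Reactants: 9 allyl 4-(allyloxy)-2-hydroxy-6-methyl-3-(trimethylsilyl)benzoate; 17 methyl 8-bromo-7-formyl-5-(4-methoxybenzyloxy)-2,2-dimethyl-4H-1,3-benzodioxine-6-carboxylate
Product: 18 diaryl ether in which the 2-oxygen of 9 replaces the bromine of 17 (C5–O–B6)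
Conditions: CuI, N,N-dimethylglycine, Cs2CO3, 4 Å MS, dioxane, 90 °C
Reagents that add atoms: none
Why: In this ligand-accelerated Ullmann diaryl ether synthesis the ortho-formyl group activates the C–Br bond, the acetonide ties back the other ortho substituent, and the ring A oxygen beyond the silane is an allyl ether rather than a sulfonate, so the phenoxide has no leaving group to expel.

Step 12
Reactants: 18 diaryl ether
Product: 19 (±)-lactol in which B5–CHO and B4–CO2Me of 18 have merged into a 3-hydroxyphthalide ring
Conditions: LiOH, THF–H2O, 0 °C; 0.5 M HCl to pH 4, 0 °C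
Reagents that add atoms: lithium hydroxide, [Li+].[OH-]
Why: Saponification with neighbouring-group participation (the aldehyde hydrate anion attacks the adjacent methyl ester) spares the di-ortho-substituted allyl benzoate of ring A, and ring–chain tautomerism gives the lactol, whose new stereocentre forms as a racemate without control.

Step 13
Reactants: 19 (±)-lactol
Product: 21 (±)-PMB acetal (lactol OH of 19 as 4-methoxybenzyl ether), via 3-chlorophthalide 20 (not isolated)
Conditions: 1-chloro-N,N,2-trimethylprop-1-en-1-amine (Ghosez reagent), CH2Cl2, 0 °C; then PMBOH, Et3N, 0 °C → rt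
Reagents that add atoms: 4-methoxybenzyl alcohol, COc1ccc(CO)cc1
Why: The chloroenamine turns the hemiacetal into its chloride under neutral conditions and base-mediated alcoholysis at the acylal carbon gives the racemic pseudo-ester, a group that is later lost by cleavage on its benzyl side rather than by slow acylal hydrolysis.

Step 14
Reactants: 21 (±)-PMB acetal
Product: 22 (±)-diol (21 without the acetonide; free B1–OH and B2–CH2OH)
Conditions: AcOH–THF–H2O (3:1:1), 45 °C
Reagents that add atoms: none
Why: Mild acid hydrolysis cleaves the aryl alkyl ketal, whereas the acylal-type PMB acetal, the PMB ether and the aryl silane need far stronger acid.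

Step 15
Reactants: 22 (±)-diol; 23 mono-tert-butyl fumarate, (E)-4-tert-butoxy-4-oxobut-2-enoic acid
Product: 24 (±)-fumarate (B2–CH2OH of 22 esterified by 23; E alkene retained)
Conditions: PPh3, DIAD, THF, 0 °C
Reagents that add atoms: none
Why: Mitsunobu esterification activates only the primary benzylic alcohol and uses the carboxylic acid, by far the most acidic partner, as nucleophile, so the neighbouring phenol stays free and no base is present that could trigger quinone methide formation.

Step 16
Reactants: 24 (±)-fumarate
Product: 25 (±)-seco acid (free ring A C6–CO2H and C3–OH; free B1–OH)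
Conditions: Pd(PPh3)4 (5 mol %), PhNHMe, THF, rt
Reagents that add atoms: none
Why: In this Tsuji–Trost deallylation zerovalent palladium ionises the allyl ester and the allyl aryl ether, and the weakly basic N-methylaniline takes up the allyl units without adding to the fumarate or deprotonating B1–OH.

Step 17
Reactants: 25 (±)-seco acid
Product: 26 (±)-depsidone phenol (C6–C(=O)–O–B1 closed; C3–OH; C4–SiMe3)
Conditions: DCC, pyridine, PPTS (cat.), CH2Cl2 (2 mM), 0 °C → rt
Reagents that add atoms: none
Why: Steglich-type carbodiimide lactonisation closes the seven-membered ring, because only B1–OH can reach the activated carboxyl intramolecularly, the ring A phenol being para to it and shielded by the silane, and the near-neutral buffer protects the benzylic fumarate.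

Step 18
Reactants: 26 (±)-depsidone phenol
Product: 27 (±)-depsidone ortho-silyl aryl triflate (C3–OTf; C4–SiMe3)
Conditions: Tf2O, pyridine, CH2Cl2, −20 → 0 °C
Reagents that add atoms: trifluoromethanesulfonic anhydride, O=S(=O)(OS(=O)(=O)C(F)(F)F)C(F)(F)F
Why: O-sulfonylation of the only free hydroxyl completes the Kobayashi-type aryne precursor after every basic and copper-mediated step is past.

Step 19
Reactants: 27 (±)-depsidone ortho-silyl aryl triflate; 15 N,N-dimethylformamide (reactant and solvent)
Product: 31 (±)-protected depsidone salicylaldehyde (C3–OH; C4–CHO), via aryne 28 (not isolated), via benzoxetene 29 (not isolated), via aminomethylidene dienone 30 (not isolated)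
Conditions: CsF (dried, 3 equiv), dry 15 (0.01 M), 25–40 °C; then pour into ice-cold 1 M HCl–THF
Reagents that add atoms: water, O
Why: Fluoride attacks the SiMe3 group at C4 and triflate leaves from C3, which gives the C3≡C4 aryne 28. The σ-withdrawing aryloxy oxygen on C5 distorts the aryne so that C3 is the electrophilic end, the carbonyl oxygen of 15 adds there while charge builds at C4 beside the C–O bond, and C2 carries only hydrogen and does not oppose this bias. The C4 carbanion closes on the iminium carbon (4-exo-trig, formal [2+2]) to benzoxetene 29, whose four-membered ring opens electrocyclically to the vinylogous amide 30, so no new ring remains; the closest known reaction type is the insertion of arynes into the C=O bond of formamides to give salicylaldehydes. No lasting stereocentre is formed and the racemic acetal carbon is not touched. Chemoselectivity rests on the absence of any O–H, N–H or allyl (ene-active) group in 27, on high dilution in neat 15, which keeps 30 away from a second aryne, and on dryness until the aryne is consumed. The cold acid quench hydrolyses 30 and holds the released dimethylamine as its salt, so it can neither add to the fumarate nor open the aryl ester.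

Step 20
Reactants: 31 (±)-protected depsidone salicylaldehyde
Product: 32 (±)-lactol (racemic form of the target)
Conditions: TFA–CH2Cl2 (1:2), anisole (10 equiv), 0 °C → rt, short time; precipitation with Et2O–hexane
Reagents that add atoms: none
Why: Acidolysis of the SN1 type on the protecting-group side removes the tert-butyl ester, the PMB ether and the PMB acetal together without water or nucleophilic solvent, so the aryl ester and the benzylic fumarate persist and the lactol is released as a racemate.

Step 21
Reactants: 32 (±)-lactol; 33 quinine or quinidine, whichever leads to the less soluble (R)-lactol salt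
Product: 34 alkaloid salt of the (R)-lactol (carboxylate at the fumarate terminus)
Conditions: 33 (1.0 equiv), acetone–EtOAc, 45 → 20 °C, seeded slurry ageing; filtration
Reagents that add atoms: none
Why: Proposed new method: the lactol carbon epimerises in solution by ring–chain tautomerism through the open formyl acid, catalysed by the carboxylate/ammonium pair, while the tertiary alkaloid base, which cannot condense with the ring A aldehyde, forms two diastereomeric salts at the fumaric acid terminus, the strongest acid of 32; if one salt is clearly less soluble its crystallisation drains the equilibrating mixture, so the lattice of the alkaloid salt alone sets the (R) centre; the closest known reaction types are the crystallisation-induced diastereomer transformation of epimerisable acids as alkaloid salts and the single-anomer crystallisation of mutarotating lactols, neither of which has been shown for a 3-hydroxyphthalide with a remote salt bridge.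

Step 22
Reactants: 34 alkaloid salt of the (R)-lactol
Product: 35 target, (R)-lactol
Conditions: 0.5 M aq. HCl, 0 °C, slurry, short contact; filter, cold water wash, dry in vacuo
Reagents that add atoms: none
Why: In this heterogeneous proton transfer (salt break) the alkaloid dissolves as its hydrochloride while the free acid is insoluble in cold water, so the lactol spends practically no time in solution and the (R) configuration fixed in step 21 is carried over.

Compound list
1 | orcinol | Cc1cc(O)cc(O)c1 | starting material
2 | 1,3-bis(methoxymethoxy)-5-methylbenzene | Cc1cc(OCOC)cc(OCOC)c1 | intermediate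
3 | 2,6-bis(methoxymethoxy)-4-methylphenyllithium | [Li]c1c(OCOC)cc(C)cc1OCOC | intermediate
4 | [2,6-bis(methoxymethoxy)-4-methylphenyl]trimethylsilane | C[Si](C)(C)c1c(OCOC)cc(C)cc1OCOC | intermediate
5 | 2,4-bis(methoxymethoxy)-6-methyl-3-(trimethylsilyl)phenyllithium | [Li]c1c(C)cc(OCOC)c([Si](C)(C)C)c1OCOC | intermediate
6 | allyl 2,4-bis(methoxymethoxy)-6-methyl-3-(trimethylsilyl)benzoate | C=CCOC(=O)c1c(C)cc(OCOC)c([Si](C)(C)C)c1OCOC | intermediate
7 | allyl 6-methyl-3-(trimethylsilyl)-2,4-bis(trimethylsilyloxy)benzoate | C=CCOC(=O)c1c(C)cc(O[Si](C)(C)C)c([Si](C)(C)C)c1O[Si](C)(C)C | intermediate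
8 | allyl 2,4-dihydroxy-6-methyl-3-(trimethylsilyl)benzoate | C=CCOC(=O)c1c(C)cc(O)c([Si](C)(C)C)c1O | intermediate
9 | allyl 4-(allyloxy)-2-hydroxy-6-methyl-3-(trimethylsilyl)benzoate | C=CCOC(=O)c1c(C)cc(OCC=C)c([Si](C)(C)C)c1O | intermediate
10 | methyl 5-bromo-2,4-dihydroxybenzoate | COC(=O)c1cc(Br)c(O)cc1O | starting material
11 | methyl 5-bromo-3-formyl-2,4-dihydroxybenzoate | COC(=O)c1cc(Br)c(O)c(C=O)c1O | intermediate
12 | methyl 5-bromo-2,4-dihydroxy-3-(hydroxymethyl)benzoate | COC(=O)c1cc(Br)c(O)c(CO)c1O | intermediate
13 | methyl 8-bromo-5-hydroxy-2,2-dimethyl-4H-1,3-benzodioxine-6-carboxylate | COC(=O)c1cc(Br)c2OC(C)(C)OCc2c1O | intermediate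
14 | methyl 8-bromo-5-(4-methoxybenzyloxy)-2,2-dimethyl-4H-1,3-benzodioxine-6-carboxylate | COC(=O)c1cc(Br)c2OC(C)(C)OCc2c1OCc1ccc(OC)cc1 | intermediate
15 | N,N-dimethylformamide | CN(C)C=O | starting material
16 | arylmagnesium chloride derived from 14 (Mg at C7) | COC(=O)c1c([Mg]Cl)c(Br)c2OC(C)(C)OCc2c1OCc1ccc(OC)cc1 | intermediate
17 | methyl 8-bromo-7-formyl-5-(4-methoxybenzyloxy)-2,2-dimethyl-4H-1,3-benzodioxine-6-carboxylate | COC(=O)c1c(C=O)c(Br)c2OC(C)(C)OCc2c1OCc1ccc(OC)cc1 | intermediate
18 | diaryl ether (C5–O–B6) from 9 and 17 | Cc1cc(OCC=C)c([Si](C)(C)C)c(Oc2c(C=O)c(C(=O)OC)c(OCc3ccc(OC)cc3)c3COC(C)(C)Oc23)c1C(=O)OCC=C | intermediate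
19 | (±)-lactol (3-hydroxyphthalide on ring B) | Cc1cc(OCC=C)c([Si](C)(C)C)c(Oc2c3C(O)OC(=O)c3c(OCc3ccc(OC)cc3)c3COC(C)(C)Oc23)c1C(=O)OCC=C | intermediate
20 | (±)-3-chlorophthalide analogue of 19 | Cc1cc(OCC=C)c([Si](C)(C)C)c(Oc2c3C(Cl)OC(=O)c3c(OCc3ccc(OC)cc3)c3COC(C)(C)Oc23)c1C(=O)OCC=C | intermediate
21 | (±)-PMB acetal | Cc1cc(OCC=C)c([Si](C)(C)C)c(Oc2c3C(OCc4ccc(OC)cc4)OC(=O)c3c(OCc3ccc(OC)cc3)c3COC(C)(C)Oc23)c1C(=O)OCC=C | intermediate
22 | (±)-diol (free B1–OH, B2–CH2OH) | Cc1cc(OCC=C)c([Si](C)(C)C)c(Oc2c(O)c(CO)c(OCc3ccc(OC)cc3)c3C(=O)OC(OCc4ccc(OC)cc4)c23)c1C(=O)OCC=C | intermediate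
23 | mono-tert-butyl fumarate | CC(C)(C)OC(=O)/C=C/C(=O)O | starting material
24 | (±)-fumarate ester of 22 | Cc1cc(OCC=C)c([Si](C)(C)C)c(Oc2c(O)c(COC(=O)/C=C/C(=O)OC(C)(C)C)c(OCc3ccc(OC)cc3)c3C(=O)OC(OCc4ccc(OC)cc4)c23)c1C(=O)OCC=C | intermediate
25 | (±)-seco acid | Cc1cc(O)c([Si](C)(C)C)c(Oc2c(O)c(COC(=O)/C=C/C(=O)OC(C)(C)C)c(OCc3ccc(OC)cc3)c3C(=O)OC(OCc4ccc(OC)cc4)c23)c1C(=O)O | intermediate
26 | (±)-depsidone phenol (C3–OH, C4–SiMe3) | Cc1cc(O)c([Si](C)(C)C)c2c1C(=O)Oc1c(COC(=O)/C=C/C(=O)OC(C)(C)C)c(OCc4ccc(OC)cc4)c3c(c1O2)C(OCc1ccc(OC)cc1)OC3=O | intermediate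
27 | (±)-depsidone ortho-silyl aryl triflate | Cc1cc(OS(=O)(=O)C(F)(F)F)c([Si](C)(C)C)c2c1C(=O)Oc1c(COC(=O)/C=C/C(=O)OC(C)(C)C)c(OCc4ccc(OC)cc4)c3c(c1O2)C(OCc1ccc(OC)cc1)OC3=O | intermediate
28 | (±)-C3≡C4 aryne | CC1=CC#CC2=C1C(=O)Oc1c(COC(=O)/C=C/C(=O)OC(C)(C)C)c(OCc4ccc(OC)cc4)c3c(c1O2)C(OCc1ccc(OC)cc1)OC3=O | intermediate
29 | benzoxetene (C3–O–CH(NMe2)–C4) | Cc1cc2OC(N(C)C)c2c2c1C(=O)Oc1c(COC(=O)/C=C/C(=O)OC(C)(C)C)c(OCc4ccc(OC)cc4)c3c(c1O2)C(OCc1ccc(OC)cc1)OC3=O | intermediate
30 | aminomethylidene dienone (C3=O, C4=CH–NMe2) | CC1=CC(=O)C(=CN(C)C)C2=C1C(=O)Oc1c(COC(=O)/C=C/C(=O)OC(C)(C)C)c(OCc4ccc(OC)cc4)c3c(c1O2)C(OCc1ccc(OC)cc1)OC3=O | intermediate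
31 | (±)-protected depsidone salicylaldehyde | Cc1cc(O)c(C=O)c2c1C(=O)Oc1c(COC(=O)/C=C/C(=O)OC(C)(C)C)c(OCc4ccc(OC)cc4)c3c(c1O2)C(OCc1ccc(OC)cc1)OC3=O | intermediate
32 | (±)-lactol, racemic form of the target | Cc1cc(O)c(C=O)c2c1C(=O)Oc1c(COC(=O)/C=C/C(=O)O)c(O)c3c(c1O2)C(O)OC3=O | intermediate
33 | quinine or quinidine (configuration of the alkaloid not encoded in the SMILES of 33 and 34) | COC1=CC2=C(C=CN=C2C=C1)C(C3CC4CCN3CC4C=C)O | starting material
34 | alkaloid salt of the (R)-lactol | Cc1cc(O)c(C=O)c2c1C(=O)Oc1c(COC(=O)/C=C/C(=O)[O-])c(O)c3c(c1O2)[C@H](O)OC3=O.COC1=CC2=C(C=CN=C2C=C1)C(C3CC4CC[NH+]3CC4C=C)O | intermediate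
35 | CNP0379578.1, (R)-lactol, (E)-fumarate | Cc1cc(O)c(C=O)c2c1C(=O)Oc1c(COC(=O)/C=C/C(=O)O)c(O)c3c(c1O2)[C@H](O)OC3=O | target

Total step count: 22.
Longest linear sequence: 17 (steps 1–5 or steps 6–10, then steps 11–22).

Steps most likely to fail

Step 21.
- The wrong diastereomeric salt or a solid solution may crystallise with either alkaloid.
- The alkaloid may deprotonate the pseudo-acid, so that the lactol ring is open in the solid.
- Epimerisation in the mother liquor may be too slow to feed the crystals.
- Fallback: it sets out from 32 and comes back at 35. The enantiomers are separated by preparative chromatography on an immobilised polysaccharide chiral stationary phase with an acidified, alcohol-free eluent below room temperature. The (R) fraction is precipitated cold. The (S) fraction is left to racemise in solution and injected again. This fallback makes no new compound (F0).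

Step 19.
- The aryne may be captured by traces of water or by the primary adduct.
- Fluoride may open the aryl ester.
- Part of the regiocontrol may be lost.
- Fallback: it sets out from 26 and comes back at 31, using the silane as an electrophilic handle instead of an aryne trigger. Ipso-iododesilylation with N-iodosuccinimide (MeCN, 0 °C), directed by the ortho hydroxyl and the β-silicon effect, gives the C4 iodide F1. Stille coupling with Bu3SnCH=CH2 (Pd2(dba)3, AsPh3, 40 °C) gives the C4 vinyl phenol F2. Ozonolysis (O3, CH2Cl2, −78 °C; Me2S) stopped at one equivalent cleaves the electron-rich styrene in preference to the electron-poor fumarate.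

Step 11.
- C–O bond formation between two di-ortho-substituted partners may be slow.
- Base-induced carbon-to-oxygen silyl migration may cost the silane at 90 °C.
- Hydrodebromination may compete.
- Fallback: it sets out from 17 and comes back at 18, replacing the hot, basic coupling by an oxidative one at room temperature. Miyaura borylation (B2pin2, PdCl2(dppf), KOAc, dioxane, 80 °C) gives the pinacol boronate F3. NaIO4/NH4OAc in aqueous acetone gives the boronic acid F4. Chan–Lam coupling of F4 with phenol 9 (Cu(OAc)2, that is divalent copper, pyridine, 4 Å MS, air, CH2Cl2, rt) forms the diaryl ether without carbonate base.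

Further compounds
F0 | step 21 | none | none
F1 | step 19 | (±)-C4 iodide (SiMe3 of 26 replaced by I) | Cc1cc(O)c(I)c2c1C(=O)Oc1c(COC(=O)/C=C/C(=O)OC(C)(C)C)c(OCc4ccc(OC)cc4)c3c(c1O2)C(OCc1ccc(OC)cc1)OC3=O
F2 | step 19 | (±)-C4 vinyl phenol | Cc1cc(O)c(C=C)c2c1C(=O)Oc1c(COC(=O)/C=C/C(=O)OC(C)(C)C)c(OCc4ccc(OC)cc4)c3c(c1O2)C(OCc1ccc(OC)cc1)OC3=O
F3 | step 11 | pinacol boronate (Br of 17 replaced by Bpin) | COC(=O)c1c(C=O)c(B2OC(C)(C)C(C)(C)O2)c2OC(C)(C)OCc2c1OCc1ccc(OC)cc1
F4 | step 11 | boronic acid (Br of 17 replaced by B(OH)2) | COC(=O)c1c(C=O)c(B(O)O)c2OC(C)(C)OCc2c1OCc1ccc(OC)cc1
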